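## Retrosynthetic overview

1. Allylic alcohol 1 → epoxy alcohol 2 → epoxy acid 3: a Sharpless epoxidation fixes both oxirane centres of the side chain, which is carried in intact.
2. Enal 4 → 5 → 6 → 7 → 8 → 9 → keto aldehyde 10: Brown (Z)-crotylation sets C5/C6, acid 3 is esterified on, the vinyl end becomes the vinyl ketone (C7–C9), and ozonolysis frees the C4 aldehyde.
3. Acrolein 11 → dienol 12 (Brown methallylation sets C11a), acylated with acid 13 to ester 14.
4. Key disconnections of the target: C9=C10 (ring-closing metathesis), C3a–C4 (Barbier allylation with allylic transposition, which creates the α-methylene lactone) and the lactone C3–C3a bond (ring-closing metathesis).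
5. Ring order, all in one flask: 14 → butenolide 15 (five-membered ring) → union with 10 to seco-adduct 16 → ten-membered carbocycle of 17.

Assumption: descriptors follow the given SMILES, (3aR,4R,5R,6S,9Z,11aR) in the core and (2S,3R) in the oxirane ester; locants C2–C11a are those of the cyclodeca[b]furan core of 17; the sense of induction of the Brown reagents is taken by analogy with the acetaldehyde and benzaldehyde cases.

## Route

Step 1
Reactants: 1 (E)-2-methylbut-2-en-1-ol
Product: 2 [(2R,3R)-2,3-dimethyloxiran-2-yl]methanol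
Conditions: Ti(OiPr)4 (10 mol %), D-(−)-diethyl tartrate (12 mol %), tBuOOH, 4 Å MS, CH2Cl2, −20 °C
Reagents that add atoms: tert-butyl hydroperoxide, CC(C)(C)OO
Why: Sharpless asymmetric epoxidation, in which the D-(−)-tartrate/Ti(OiPr)4 catalyst delivers oxygen to one face of the E-trisubstituted allylic alcohol and so sets both oxirane carbons (2R,3R) with the two methyl groups cis.

Step 2
Reactants: 2 [(2R,3R)-2,3-dimethyloxiran-2-yl]methanol
Product: 3 (2S,3R)-2,3-dimethyloxirane-2-carboxylic acid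
Conditions: RuCl3·xH2O (2 mol %), NaIO4, MeCN/EtOAc/H2O, 0 °C to rt
Reagents that add atoms: sodium periodate, [Na+].[O-]I(=O)(=O)=O
Why: Catalytic ruthenium tetroxide oxidation (Sharpless conditions) takes the primary alcohol to the acid without opening the oxirane; no stereocentre is touched and C2 becomes S only because the CIP priorities change.

Step 3
Reactants: 4 3-methylbut-2-enal
Product: 5 (3S,4R)-3,6-dimethylhepta-1,5-dien-4-ol
Conditions: cis-2-butene, n-BuLi, KOtBu, THF, −78 to −45 °C; (+)-Ipc2BOMe, −78 °C; BF3·OEt2; then 4, −78 °C; NaOH, H2O2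
Reagents that add atoms: cis-but-2-ene, C/C=C\C, delivered as (Z)-but-2-en-1-ylbis(isopinocampheyl)borane, C/C=C\CB([C@H]1C[C@H]2C[C@@H]([C@@H]1C)C2(C)C)[C@H]1C[C@H]2C[C@@H]([C@@H]1C)C2(C)C
Why: Brown asymmetric crotylboration, in which the (Z)-crotylborane adds 1,2 to the enal through a chair Zimmerman–Traxler transition state (Z gives syn) and the isopinocampheyl groups direct attack to the Re face, setting C3 (S) and C4 (R).

Step 4
Reactants: 5 (3S,4R)-3,6-dimethylhepta-1,5-dien-4-ol; 3 (2S,3R)-2,3-dimethyloxirane-2-carboxylic acid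
Product: 6 (3S,4R)-3,6-dimethylhepta-1,5-dien-4-yl (2S,3R)-2,3-dimethyloxirane-2-carboxylate
Conditions: 2,4,6-Cl3C6H2COCl, Et3N, THF, rt; then 5, DMAP, PhMe, rt
Reagents that add atoms: none
Why: Yamaguchi esterification through the mixed trichlorobenzoic anhydride acylates the hindered secondary alcohol with retention at every stereocentre.

Step 5
Reactants: 6 (3S,4R)-3,6-dimethylhepta-1,5-dien-4-yl (2S,3R)-2,3-dimethyloxirane-2-carboxylate
Product: 7 (3S,4R)-3,6-dimethyl-1-oxohept-5-en-4-yl (2S,3R)-2,3-dimethyloxirane-2-carboxylate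
Conditions: PdCl2(PhCN)2 (12 mol %), CuCl2·2H2O (12 mol %), AgNO2 (6 mol %), O2 (1 atm), tBuOH/MeNO2 15:1, rt
Reagents that add atoms: dioxygen, O=O
Why: Nitrite-modified anti-Markovnikov Wacker oxidation converts only the monosubstituted olefin into the aldehyde, helped by the homoallylic ester oxygen, while the trisubstituted olefin is inert to the palladium catalyst and no stereocentre is touched.

Step 6
Reactants: 7 (3S,4R)-3,6-dimethyl-1-oxohept-5-en-4-yl (2S,3R)-2,3-dimethyloxirane-2-carboxylate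
Product: 8 (3RS,5S,6R)-3-hydroxy-5,8-dimethylnona-1,7-dien-6-yl (2S,3R)-2,3-dimethyloxirane-2-carboxylate
Conditions: CH2=CHMgBr, THF, −78 °C; aq. NH4Cl
Reagents that add atoms: vinylmagnesium bromide, C=C[Mg]Br
Why: Grignard 1,2-addition at −78 °C is far faster at the aldehyde than at the hindered glycidic ester; the new carbinol centre forms as a mixture that is erased in the next step.

Step 7
Reactants: 8 (3RS,5S,6R)-3-hydroxy-5,8-dimethylnona-1,7-dien-6-yl (2S,3R)-2,3-dimethyloxirane-2-carboxylate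
Product: 9 (5S,6R)-5,8-dimethyl-3-oxonona-1,7-dien-6-yl (2S,3R)-2,3-dimethyloxirane-2-carboxylate
Conditions: Dess–Martin periodinane, CH2Cl2, 0 °C to rt
Reagents that add atoms: none
Why: Dess–Martin oxidation of the secondary allylic alcohol gives the vinyl ketone under near-neutral conditions that leave oxirane, ester and olefins alone.

Step 8
Reactants: 9 (5S,6R)-5,8-dimethyl-3-oxonona-1,7-dien-6-yl (2S,3R)-2,3-dimethyloxirane-2-carboxylate
Product: 10 (2R,3S)-3-methyl-1,5-dioxohept-6-en-2-yl (2S,3R)-2,3-dimethyloxirane-2-carboxylate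
Conditions: O3, CH2Cl2, −78 °C (Sudan Red 7B end point); Me2S
Reagents that add atoms: ozone, [O-][O+]=O
Why: Chemoselective ozonolysis (Criegee mechanism, reductive work-up) cleaves the electron-rich trisubstituted olefin much faster than the electron-poor vinyl ketone and frees the C2 aldehyde without touching the adjacent stereocentre.

Step 9
Reactants: 11 prop-2-enal
Product: 12 (3R)-5-methylhexa-1,5-dien-3-ol
Conditions: CH2=C(CH3)CH2MgCl, (+)-Ipc2BOMe, Et2O, −78 °C to rt; then 11, −78 °C; NaOH, H2O2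
Reagents that add atoms: methallylmagnesium chloride, C=C(C)C[Mg]Cl, delivered as (2-methylprop-2-en-1-yl)bis(isopinocampheyl)borane, C=C(C)CB([C@H]1C[C@H]2C[C@@H]([C@@H]1C)C2(C)C)[C@H]1C[C@H]2C[C@@H]([C@@H]1C)C2(C)C
Why: Brown asymmetric allylboration, in which the B-methallyl reagent adds 1,2 to acrolein through a chair transition state on the Re face and sets the carbinol centre as R.

Step 10
Reactants: 12 (3R)-5-methylhexa-1,5-dien-3-ol; 13 2-(bromomethyl)prop-2-enoic acid
Product: 14 (3R)-5-methylhexa-1,5-dien-3-yl 2-(bromomethyl)prop-2-enoate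
Conditions: DCC, DMAP (cat.), CH2Cl2, 0 °C
Reagents that add atoms: none
Why: Steglich esterification at 0 °C acylates the secondary alcohol faster than DMAP displaces the allylic bromide, with retention at the carbinol centre.

Step 11
Reactants: 14 (3R)-5-methylhexa-1,5-dien-3-yl 2-(bromomethyl)prop-2-enoate; 10 (2R,3S)-3-methyl-1,5-dioxohept-6-en-2-yl (2S,3R)-2,3-dimethyloxirane-2-carboxylate
Product: 17 CNP0227299.4 [(3aR,4R,5R,6S,9Z,11aR)-4-hydroxy-6,10-dimethyl-3-methylidene-2,8-dioxo-2,3,3a,4,5,6,7,8,11,11a-decahydrocyclodeca[b]furan-5-yl (2S,3R)-2,3-dimethyloxirane-2-carboxylate], via butenolide 15 (not isolated), via seco-adduct 16 (not isolated)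
Conditions: second-generation Grubbs catalyst (5 mol %), PhMe, 80 °C; then 10, In powder, THF, rt, sonication; then H2O (2 equiv), PhMe (to 1 mM), second-generation Hoveyda–Grubbs catalyst (15 mol %), 80 °C
Reagents that add atoms: none
Why: Proposed new method: three known reactions are telescoped in one flask, namely ring-closing metathesis of the bromomethylacrylate onto the vinyl group to give butenolide 15, addition of its allylindium reagent to aldehyde 10 through a chair Zimmerman–Traxler transition state anti to the C5 side chain of the butenolide (closest known type: Barbier reactions of 3-(bromomethyl)furan-2(5H)-ones, which here set C3a and C4 from C11a and unveil the α-methylene lactone), and a second ring-closing metathesis between the methallyl group and the vinyl ketone that closes the ten-membered ring, whose size enforces the Z olefin (closest known type: macrocyclic enone ring-closing metathesis).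

## Compound list

1 | (E)-2-methylbut-2-en-1-ol | C/C=C(\C)CO | starting material
2 | [(2R,3R)-2,3-dimethyloxiran-2-yl]methanol | OC[C@@]1(C)O[C@@H]1C | intermediate
3 | (2S,3R)-2,3-dimethyloxirane-2-carboxylic acid | OC(=O)[C@@]1(C)O[C@@H]1C | intermediate
4 | 3-methylbut-2-enal | CC(C)=CC=O | starting material
5 | (3S,4R)-3,6-dimethylhepta-1,5-dien-4-ol | C=C[C@H](C)[C@@H](O)C=C(C)C | intermediate
6 | (3S,4R)-3,6-dimethylhepta-1,5-dien-4-yl (2S,3R)-2,3-dimethyloxirane-2-carboxylate | C=C[C@H](C)[C@@H](OC(=O)[C@@]1(C)O[C@@H]1C)C=C(C)C | intermediate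
7 | (3S,4R)-3,6-dimethyl-1-oxohept-5-en-4-yl (2S,3R)-2,3-dimethyloxirane-2-carboxylate | O=CC[C@H](C)[C@@H](OC(=O)[C@@]1(C)O[C@@H]1C)C=C(C)C | intermediate
8 | (3RS,5S,6R)-3-hydroxy-5,8-dimethylnona-1,7-dien-6-yl (2S,3R)-2,3-dimethyloxirane-2-carboxylate (C3 epimers) | C=CC(O)C[C@H](C)[C@@H](OC(=O)[C@@]1(C)O[C@@H]1C)C=C(C)C | intermediate
9 | (5S,6R)-5,8-dimethyl-3-oxonona-1,7-dien-6-yl (2S,3R)-2,3-dimethyloxirane-2-carboxylate | C=CC(=O)C[C@H](C)[C@@H](OC(=O)[C@@]1(C)O[C@@H]1C)C=C(C)C | intermediate
10 | (2R,3S)-3-methyl-1,5-dioxohept-6-en-2-yl (2S,3R)-2,3-dimethyloxirane-2-carboxylate | C=CC(=O)C[C@H](C)[C@@H](OC(=O)[C@@]1(C)O[C@@H]1C)C=O | intermediate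
11 | prop-2-enal (acrolein) | C=CC=O | starting material
12 | (3R)-5-methylhexa-1,5-dien-3-ol | C=C[C@H](O)CC(C)=C | intermediate
13 | 2-(bromomethyl)prop-2-enoic acid | C=C(CBr)C(=O)O | starting material
14 | (3R)-5-methylhexa-1,5-dien-3-yl 2-(bromomethyl)prop-2-enoate | C=C[C@H](OC(=O)C(=C)CBr)CC(C)=C | intermediate
15 | (5R)-3-(bromomethyl)-5-(2-methylprop-2-en-1-yl)furan-2(5H)-one | BrCC1=C[C@@H](CC(C)=C)OC1=O | intermediate
16 | (1R,2R,3S)-1-hydroxy-3-methyl-1-[(2R,3R)-4-methylidene-2-(2-methylprop-2-en-1-yl)-5-oxooxolan-3-yl]-5-oxohept-6-en-2-yl (2S,3R)-2,3-dimethyloxirane-2-carboxylate | C=C1C(=O)O[C@H](CC(C)=C)[C@H]1[C@@H](O)[C@H](OC(=O)[C@@]2(C)O[C@@H]2C)[C@@H](C)CC(=O)C=C | intermediate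
17 | CNP0227299.4, (3aR,4R,5R,6S,9Z,11aR)-4-hydroxy-6,10-dimethyl-3-methylidene-2,8-dioxo-2,3,3a,4,5,6,7,8,11,11a-decahydrocyclodeca[b]furan-5-yl (2S,3R)-2,3-dimethyloxirane-2-carboxylate | C=C1C(=O)O[C@@H]2C/C(C)=C\C(=O)C[C@H](C)[C@@H](OC(=O)[C@@]3(C)O[C@@H]3C)[C@H](O)[C@@H]12 | target

## Step count and risks

Total step count: 11. Longest linear sequence: 8 steps (steps 1, 2, 4, 5, 6, 7, 8, 11).

Step 11 is the most likely to fail. The telescoping is untested, the Barbier face set by the butenolide must override the Felkin preference of the α-acyloxy aldehyde, and the last ring closure joins two poorly initiating olefins into a trisubstituted enone in a ten-membered ring. The fallback runs the end game stepwise at the alcohol oxidation level; it sets out from 8 and 14 and comes back at 17. Ozonolysis of 8 (O3; Me2S) gives the hydroxy aldehyde (2R,3S)-5-hydroxy-3-methyl-1-oxohept-6-en-2-yl (2S,3R)-2,3-dimethyloxirane-2-carboxylate F1, which exists mainly as its six-membered lactol. Ester 14 is cyclized separately with the second-generation Grubbs catalyst and 15 is isolated. An aqueous indium Barbier reaction (In, THF/aq. NH4Cl) of 15 with F1 gives the diol (1R,2R,3S)-1,5-dihydroxy-3-methyl-1-[(2R,3R)-4-methylidene-2-(2-methylprop-2-en-1-yl)-5-oxooxolan-3-yl]hept-6-en-2-yl (2S,3R)-2,3-dimethyloxirane-2-carboxylate F2. Ring-closing metathesis then starts on the electron-neutral vinyl carbinol and closes onto the methallyl group to give the macrocyclic allylic alcohol (3aR,4R,5R,6S,9Z,11aR)-4,8-dihydroxy-6,10-dimethyl-3-methylidene-2-oxo-2,3,3a,4,5,6,7,8,11,11a-decahydrocyclodeca[b]furan-5-yl (2S,3R)-2,3-dimethyloxirane-2-carboxylate F3. MnO2 oxidizes only the allylic C8 hydroxyl and gives 17.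

Step 5 is the second risk. Aldehyde selectivity of the Wacker oxidation may drop at the α-branched olefin, and transient zerovalent palladium could ionize the allylic ester. The fallback sets out from 6 and comes back at 7: hydroboration of the terminal olefin with 9-BBN and NaBO3·4H2O work-up gives the primary alcohol (3S,4R)-1-hydroxy-3,6-dimethylhept-5-en-4-yl (2S,3R)-2,3-dimethyloxirane-2-carboxylate F4, and Dess–Martin oxidation of F4 gives 7.

Step 8 is the third risk. Over-ozonolysis of the vinyl ketone and the lability of the α-acyloxy aldehyde can erode the yield. The fallback sets out from 9 and comes back at 10: dihydroxylation of the trisubstituted olefin (OsO4 cat., NMO) gives the diol (5S,6R)-7,8-dihydroxy-5,8-dimethyl-3-oxonon-1-en-6-yl (2S,3R)-2,3-dimethyloxirane-2-carboxylate F5, and NaIO4 cleavage of F5 in buffered aqueous THF gives 10.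

Further compounds
F1 | step 11 | (2R,3S)-5-hydroxy-3-methyl-1-oxohept-6-en-2-yl (2S,3R)-2,3-dimethyloxirane-2-carboxylate (C5 epimers) | C=CC(O)C[C@H](C)[C@@H](OC(=O)[C@@]1(C)O[C@@H]1C)C=O
F2 | step 11 | (1R,2R,3S)-1,5-dihydroxy-3-methyl-1-[(2R,3R)-4-methylidene-2-(2-methylprop-2-en-1-yl)-5-oxooxolan-3-yl]hept-6-en-2-yl (2S,3R)-2,3-dimethyloxirane-2-carboxylate (C5 epimers) | C=C1C(=O)O[C@H](CC(C)=C)[C@H]1[C@@H](O)[C@H](OC(=O)[C@@]2(C)O[C@@H]2C)[C@@H](C)CC(O)C=C
F3 | step 11 | (3aR,4R,5R,6S,9Z,11aR)-4,8-dihydroxy-6,10-dimethyl-3-methylidene-2-oxo-2,3,3a,4,5,6,7,8,11,11a-decahydrocyclodeca[b]furan-5-yl (2S,3R)-2,3-dimethyloxirane-2-carboxylate (C8 epimers) | C=C1C(=O)O[C@@H]2C/C(C)=C\C(O)C[C@H](C)[C@@H](OC(=O)[C@@]3(C)O[C@@H]3C)[C@H](O)[C@@H]12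
F4 | step 5 | (3S,4R)-1-hydroxy-3,6-dimethylhept-5-en-4-yl (2S,3R)-2,3-dimethyloxirane-2-carboxylate | OCC[C@H](C)[C@@H](OC(=O)[C@@]1(C)O[C@@H]1C)C=C(C)C
F5 | step 8 | (5S,6R)-7,8-dihydroxy-5,8-dimethyl-3-oxonon-1-en-6-yl (2S,3R)-2,3-dimethyloxirane-2-carboxylate (C7 epimers) | C=CC(=O)C[C@H](C)[C@@H](OC(=O)[C@@]1(C)O[C@@H]1C)C(O)C(C)(C)O
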